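## Retrosynthetic overview

1. Target ⇐ silyl ether cleavage, C2 acetylation and C2 ketone reduction; the δ-lactone (C3–CH2 and C4–O bonds) ⇐ Michael addition–lactonisation of a 4-hydroxy-2-oxoguaianolide onto a 2-arylacrylate.
2. 2-Arylacrylate ⇐ 4-chlorotoluene via a cyclic benzylic ether, ring-opening and stereoconvergent Negishi coupling (benzylic centre), then borylation/Suzuki coupling with methyl 2-bromoacrylate.
3. Guaianolide ⇐ trans-γ-lactone from a C7 aldol with methyl bromopyruvate, directed C8 reduction and Zn elimination; the cycloheptanone ⇐ one-carbon ring expansion (diazoalkane 1,2-shift) of a chlorine-blocked cyclohexanone.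
4. Cyclohexanone ⇐ Diels–Alder adduct of a selenylated (S)-4-hydroxy-4-methylcyclopentenone with a 2-silyloxypentadiene (C4 controls C10); cyclopentenone ⇐ asymmetric aldolisation of the cis-enedione from 2,5-dimethylfuran.
5. Ring order: cyclopentenone → cyclohexene (Diels–Alder) → cycloheptane (ring expansion) → γ-lactone → δ-lactone; the benzene ring is bought.

Convention: C1–C15 are guaiane locants of the target core (C2 = CHOAc, C4 = CMe–O, C1=C5, C7/C8 = γ-lactone fusion, C10 = CHMe, C11–C13 = lactone carbons); C1'–C3' are C=O, CHAr and CH2 of the δ-lactone.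

Assumption: (S)-i-Pr-Pybox is taken to give the (R)-benzylic centre; if the sense is opposite, the enantiomeric ligand is used.

## Route

Step 1
Reactants: 1 2,5-dimethylfuran
Product: 2 (Z)-hex-3-ene-2,5-dione
Conditions: mCPBA (1.05 equiv), CH2Cl2, 0 °C
Reagents that add atoms: m-chloroperbenzoic acid, OOC(=O)c1cccc(Cl)c1
Why: Oxidative ring-opening of the furan (epoxidation then ring cleavage) gives the enedione with the Z geometry inherited from the ring.

Step 2
Reactants: 2 (Z)-hex-3-ene-2,5-dione
Product: 3 (S)-4-hydroxy-4-methylcyclopent-2-en-1-one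
Conditions: ProPhenol (10 mol%, using the enantiomer that gives the (S)-cyclopentenone), Et2Zn (20 mol%), 4 Å MS, THF, −20 °C
Reagents that add atoms: none
Why: Proposed new method: the dinuclear Zn–ProPhenol catalyst forms a zinc enolate of one acetyl group on one Zn while the second Zn binds the other carbonyl, which the cis-alkene holds within reach, so the enolate adds to one enantiotopic ketone face in a 5-(enolendo)-exo-trig aldol that closes the ring and sets C4; the tertiary aldolate cannot dehydrate (a cyclopentadienone would result) and turns over by proton exchange with fresh 2; the closest known reactions are the Zn–ProPhenol direct aldol of methyl ketones with aldehydes and the racemic Na2CO3-mediated cyclisation of 2.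

Step 3
Reactants: 3 (S)-4-hydroxy-4-methylcyclopent-2-en-1-one
Product: 4 (S)-4-hydroxy-4-methyl-2-(phenylselanyl)cyclopent-2-en-1-one
Conditions: PhSeCl (1.2 equiv), pyridine, CH2Cl2, 0 → 23 °C
Reagents that add atoms: phenylselenenyl chloride, Cl[Se]c1ccccc1
Why: α-Selenenylation of the enone (pyridine conjugate addition, Se capture of the enolate, loss of pyridine) places PhSe on the α-carbon (future C1) only, which activates the dienophile and prepares the later C1=C5 double bond.

Step 4
Reactants: 5 (E)-pent-3-en-2-one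
Product: 6 tert-butyl(dimethyl){[(3E)-penta-1,3-dien-2-yl]oxy}silane
Conditions: TBSOTf, Et3N, Et2O, 0 °C
Reagents that add atoms: tert-butyldimethylsilyl triflate, CC(C)(C)[Si](C)(C)OS(=O)(=O)C(F)(F)F
Why: Soft enolisation of the methyl ketone at its CH3 group gives the 2-silyloxy diene with the E-propenyl unit intact (silyl dienol ether formation).

Step 5
Reactants: 4 (S)-4-hydroxy-4-methyl-2-(phenylselanyl)cyclopent-2-en-1-one; 6 tert-butyl(dimethyl){[(3E)-penta-1,3-dien-2-yl]oxy}silane
Product: 7 (3S,3aS,7S,7aR)-5-(tert-butyldimethylsilyloxy)-3-hydroxy-3,7-dimethyl-7a-(phenylselanyl)-2,3,3a,4,7,7a-hexahydro-1H-inden-1-one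
Conditions: 6 (2 equiv), BHT (cat.), toluene, 90 °C, sealed tube
Reagents that add atoms: none
Why: Diels–Alder reaction in which the CH2 terminus of the 2-silyloxydiene bonds to the enone β-carbon C5 ("para" rule), the diene adds syn to the C4–OH (anti to the C4 methyl, as with p-quinols) and endo to the ring ketone, which sets C10 (methyl cis to C4–O, trans to SePh) and gives the regiodefined C8 enol ether.

Step 6
Reactants: 7 Diels–Alder adduct
Product: 9 (3S,7S)-5-(tert-butyldimethylsilyloxy)-3-hydroxy-3,7-dimethyl-2,3,4,7-tetrahydro-1H-inden-1-one, via selenoxide 8 (not isolated)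
Conditions: mCPBA (1.0 equiv), CH2Cl2, −78 °C; i-Pr2NH (2 equiv), → 23 °C; used at once
Reagents that add atoms: none
Why: Selenide oxidation and selenoxide syn-elimination; the ring-fusion C5–H is nearly eclipsed with C1–Se in the five-membered ring, so the conjugated C1=C5 enone forms and not the C1=C10 isomer.

Step 7
Reactants: 9 silyloxy dienone
Product: 10 (3S,6S,7R)-6-chloro-3-hydroxy-3,7-dimethyl-2,3,6,7-tetrahydro-1H-indene-1,5(4H)-dione
Conditions: NCS, THF, −40 → 0 °C; used crude and cold
Reagents that add atoms: N-chlorosuccinimide, O=C1CCC(=O)N1Cl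
Why: Electrophilic α-chlorination of the silyl enol ether occurs at C9 anti to the neighbouring C10 methyl; the chlorine then blocks migration of C9 and relays configuration to C7.

Step 8
Reactants: 10 chloro diketone; 11 methyl 3-bromo-2-oxopropanoate
Product: 14 methyl (4S,7R,9S,10R)-13-bromo-9-chloro-4,11-dihydroxy-2,8-dioxoguai-1(5)-en-12-oate (C11 epimers), via C-silyl ketone 12 (not isolated), via enol silane 13 (not isolated)
Conditions: TMSCHN2 (1.3 equiv), Sc(OTf)3 (10 mol%), CH2Cl2, −40 → 0 °C; then 11, −78 °C; 1 M HCl work-up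
Reagents that add atoms: (trimethylsilyl)diazomethane, C[Si](C)(C)C=[N+]=[N-]
Why: Sc(III)-catalysed diazoalkane–ketone homologation (Tiffeneau–Demjanov-type 1,2-shift, six- to seven-membered ring): TMSCHN2 adds to the saturated α-chloro ketone and not to the hindered enone, the non-halogenated C6 migrates with loss of N2 because a CHCl carbon does not migrate, 1,3-Brook shift gives the regiodefined C7 enol silane, and its Mukaiyama aldol with 11 occurs anti to the pseudo-axial C9–Cl, which sets C7.

Step 9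
Reactants: 14 chloro aldol
Product: 15 methyl (4S,7R,10S)-13-bromo-4,11-dihydroxy-2,8-dioxoguai-1(5)-en-12-oate (C11 epimers)
Conditions: SmI2 (2.2 equiv), THF–MeOH, −78 °C
Reagents that add atoms: none
Why: Samarium diiodide reduces the α-chloro ketone within seconds at −78 °C (samarium enolate on the C9 side, then protonation) and leaves the enone, primary bromide, ester and C7 untouched.

Step 10
Reactants: 15 β-hydroxy ketone
Product: 17 (4S,7S,8S,10S)-13-bromo-4,11-dihydroxy-2-oxoguai-1(5)-en-12,8-olide (7,8-trans; C11 epimers), via diol ester 16 (not isolated)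
Conditions: Me4NBH(OAc)3 (1.5 equiv), MeCN–AcOH, −30 °C; then CSA (cat.), CH2Cl2, 23 °C
Reagents that add atoms: none
Why: Hydroxyl-directed (Evans–Saksena) reduction in which the borohydride bound to the C11 hydroxyl delivers hydride to the saturated C8 ketone on the face of the C7 side chain, giving the 7,8-trans alcohol (the tetrasubstituted C2 enone reacts far more slowly at −30 °C), and acid then closes the trans-fused γ-lactone.

Step 11
Reactants: 17 bromohydrin lactone
Product: 18 (4S,7R,8S,10S)-4-hydroxy-2-oxoguaia-1(5),11(13)-dien-12,8-olide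
Conditions: Zn dust, NaI (cat.), AcOH–THF, 40 °C
Reagents that add atoms: none
Why: Zinc-mediated reductive β-elimination of the bromohydrin (insertion into C–Br, loss of the neighbouring hydroxyl) gives the exocyclic 11(13)-alkene regiospecifically.

Step 12
Reactants: 19 4-chlorotoluene
Product: 20 1-(5-chloro-2-methylphenyl)ethan-1-one
Conditions: AcCl, AlCl3, CH2Cl2, 0 → 23 °C
Reagents that add atoms: acetyl chloride, CC(=O)Cl
Why: Friedel–Crafts acylation goes ortho to the activating methyl group (para position blocked, chlorine deactivating).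

Step 13
Reactants: 20 1-(5-chloro-2-methylphenyl)ethan-1-one
Product: 21 1-[2-(bromomethyl)-5-chlorophenyl]ethan-1-one
Conditions: NBS, AIBN (cat.), PhCF3, 80 °C
Reagents that add atoms: N-bromosuccinimide, O=C1CCC(=O)N1Br
Why: Wohl–Ziegler radical bromination at the only benzylic C–H position.

Step 14
Reactants: 21 1-[2-(bromomethyl)-5-chlorophenyl]ethan-1-one
Product: 23 rac-6-chloro-1-methyl-1,3-dihydro-2-benzofuran, via bromo alcohol 22 (not isolated)
Conditions: NaBH4, MeOH, 0 °C; then K2CO3, 23 °C
Reagents that add atoms: none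
Why: Ketone reduction followed by intramolecular Williamson etherification (5-exo-tet) gives the cyclic benzylic ether, which masks the benzylic alcohol and keeps the secondary benzylic carbon as a latent electrophile.

Step 15
Reactants: 23 rac-6-chloro-1-methyl-1,3-dihydro-2-benzofuran; 24 3-bromopropyl acetate
Product: 27 (4R)-4-[5-chloro-2-(hydroxymethyl)phenyl]pentyl acetate, via benzylic bromide 25 (not isolated), via alkylzinc bromide 26 (not isolated)
Conditions: 23, TMSBr, CH2Cl2, 0 °C, evaporate; 24, Zn, I2 (cat.), DMA, 70 °C; combine, NiBr2·glyme (10 mol%), (S)-i-Pr-Pybox (13 mol%), DMA, 0 °C; citric acid, MeOH work-up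
Reagents that add atoms: none
Why: Silyl bromide cleaves the cyclic ether at the secondary benzylic C–O (SN1-like) to the racemic benzylic bromide, which undergoes Ni/Pybox stereoconvergent Negishi coupling (benzylic radical captured by the chiral Ni–alkyl) to set the (R)-benzylic centre, the aryl chloride being inert.

Step 16
Reactants: 27 (4R)-4-[5-chloro-2-(hydroxymethyl)phenyl]pentyl acetate
Product: 28 (4R)-4-[2-(tert-butyldimethylsilyloxymethyl)-5-chlorophenyl]pentyl acetate
Conditions: TBSCl, imidazole, DMF, 23 °C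
Reagents that add atoms: tert-butyldimethylsilyl chloride, CC(C)(C)[Si](C)(C)Cl
Why: Silylation of the primary benzylic alcohol so that it is not acetylated later.

Step 17
Reactants: 28 aryl chloride; 29 methyl 2-bromoprop-2-enoate
Product: 31 methyl 2-{3-[(2R)-5-acetoxypentan-2-yl]-4-(tert-butyldimethylsilyloxymethyl)phenyl}prop-2-enoate, via aryl boronate 30 (not isolated)
Conditions: B2pin2, Pd2(dba)3 (2 mol%), XPhos (8 mol%), KOAc, dioxane, 100 °C; then 29, aq. K3PO4, 50 °C
Reagents that add atoms: none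
Why: One-pot Miyaura borylation of the aryl chloride and Suzuki–Miyaura coupling with the α-bromoacrylate gives the 2-arylacrylate without touching acetate or silyl ether.

Step 18
Reactants: 18 guaianolide enone; 31 2-arylacrylate
Product: 33 keto lactone (target skeleton with C2=O in place of C2H–OAc; benzylic OH as TBS ether), via Michael adduct 32 (not isolated)
Conditions: 18, LiHMDS (2.1 equiv), THF, −78 °C; 31 (1.5 equiv), −78 → −20 °C; AcOH, −78 °C
Reagents that add atoms: none
Why: Michael addition–lactonisation in which the C4 alkoxide/C3 enolate dianion adds through C3 to the 2-arylacrylate, only the C3 epimer cis to the C4 alkoxide can close the δ-lactone (C3 epimerises α to the ketone), and protonation of the benzylic lactone enolate from the convex face gives the C2' epimer with pseudo-equatorial aryl, which is also the thermodynamic one.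

Step 19
Reactants: 33 keto lactone
Product: 34 C2 alcohol (target skeleton with free C2–OH cis to the δ-lactone; benzylic TBS ether)
Conditions: NaBH4, CeCl3·7H2O, MeOH, −78 °C
Reagents that add atoms: none
Why: Luche 1,2-reduction in which hydride attacks the C2 enone carbonyl from the face opposite the adjacent C3 substituent and the C10 methyl; lactones, acetate and the α-methylene lactone are not reduced.

Step 20
Reactants: 34 C2 alcohol
Product: 35 O-TBS ether of the target
Conditions: Ac2O, pyridine, DMAP (cat.), CH2Cl2, 0 → 23 °C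
Reagents that add atoms: acetic anhydride, CC(=O)OC(C)=O
Why: DMAP-catalysed acetylation of the only free hydroxyl group.

Step 21
Reactants: 35 O-TBS ether of the target
Product: 36 target CNP0205574.1
Conditions: HF·pyridine, THF, 0 °C
Reagents that add atoms: none
Why: Fluoride cleavage of the primary benzylic silyl ether; acetates, lactones and the α-methylene lactone are stable to buffered HF.

## Compound list

1 | 2,5-dimethylfuran | Cc1ccc(C)o1 | starting material
2 | (Z)-hex-3-ene-2,5-dione | CC(=O)/C=C\C(C)=O | intermediate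
3 | (S)-4-hydroxy-4-methylcyclopent-2-en-1-one | O=C1C=C[C@@](C)(O)C1 | intermediate
4 | (S)-4-hydroxy-4-methyl-2-(phenylselanyl)cyclopent-2-en-1-one | O=C1C([Se]c2ccccc2)=C[C@@](C)(O)C1 | intermediate
5 | (E)-pent-3-en-2-one | C/C=C/C(C)=O | starting material
6 | tert-butyl(dimethyl){[(3E)-penta-1,3-dien-2-yl]oxy}silane | C/C=C/C(=C)O[Si](C)(C)C(C)(C)C | intermediate
7 | (3S,3aS,7S,7aR)-5-(tert-butyldimethylsilyloxy)-3-hydroxy-3,7-dimethyl-7a-(phenylselanyl)-2,3,3a,4,7,7a-hexahydro-1H-inden-1-one (cis-fused; 7-Me cis to 3-OH, trans to SePh) | C[C@H]1C=C(O[Si](C)(C)C(C)(C)C)C[C@H]2[C@@](C)(O)CC(=O)[C@@]12[Se]c1ccccc1 | intermediate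
8 | Se-oxide of 7 | C[C@H]1C=C(O[Si](C)(C)C(C)(C)C)C[C@H]2[C@@](C)(O)CC(=O)[C@@]12[Se](=O)c1ccccc1 | intermediate
9 | (3S,7S)-5-(tert-butyldimethylsilyloxy)-3-hydroxy-3,7-dimethyl-2,3,4,7-tetrahydro-1H-inden-1-one | C[C@H]1C=C(O[Si](C)(C)C(C)(C)C)CC2=C1C(=O)C[C@]2(C)O | intermediate
10 | (3S,6S,7R)-6-chloro-3-hydroxy-3,7-dimethyl-2,3,6,7-tetrahydro-1H-indene-1,5(4H)-dione (Cl trans to 7-Me) | C[C@H]1[C@H](Cl)C(=O)CC2=C1C(=O)C[C@]2(C)O | intermediate
11 | methyl 3-bromo-2-oxopropanoate | COC(=O)C(=O)CBr | starting material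
12 | (4S,9S,10R)-9-chloro-4-hydroxy-7-(trimethylsilyl)-11,12,13-trinorguai-1(5)-ene-2,8-dione (C7 epimers) | C[C@H]1[C@H](Cl)C(=O)C([Si](C)(C)C)CC2=C1C(=O)C[C@]2(C)O | intermediate
13 | (4S,9S,10R)-9-chloro-4-hydroxy-8-[(trimethylsilyl)oxy]-11,12,13-trinorguaia-1(5),7-dien-2-one | C[C@H]1[C@H](Cl)C(O[Si](C)(C)C)=CCC2=C1C(=O)C[C@]2(C)O | intermediate
14 | methyl (4S,7R,9S,10R)-13-bromo-9-chloro-4,11-dihydroxy-2,8-dioxoguai-1(5)-en-12-oate (C7 side chain cis to C10-Me, trans to Cl; C11 epimers) | C[C@H]1[C@H](Cl)C(=O)[C@@H](C(O)(CBr)C(=O)OC)CC2=C1C(=O)C[C@]2(C)O | intermediate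
15 | methyl (4S,7R,10S)-13-bromo-4,11-dihydroxy-2,8-dioxoguai-1(5)-en-12-oate (C11 epimers) | C[C@H]1CC(=O)[C@@H](C(O)(CBr)C(=O)OC)CC2=C1C(=O)C[C@]2(C)O | intermediate
16 | methyl (4S,7S,8S,10S)-13-bromo-4,8,11-trihydroxy-2-oxoguai-1(5)-en-12-oate (8-OH trans to C7 side chain) | C[C@H]1C[C@H](O)[C@@H](C(O)(CBr)C(=O)OC)CC2=C1C(=O)C[C@]2(C)O | intermediate
17 | (4S,7S,8S,10S)-13-bromo-4,11-dihydroxy-2-oxoguai-1(5)-en-12,8-olide (trans-fused lactone; C11 epimers) | OC1(CBr)C(=O)O[C@H]2C[C@H](C)C3=C(C[C@H]12)[C@@](C)(O)CC3=O | intermediate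
18 | (4S,7R,8S,10S)-4-hydroxy-2-oxoguaia-1(5),11(13)-dien-12,8-olide | C=C1C(=O)O[C@H]2C[C@H](C)C3=C(C[C@H]12)[C@@](C)(O)CC3=O | intermediate
19 | 4-chlorotoluene | Cc1ccc(Cl)cc1 | starting material
20 | 1-(5-chloro-2-methylphenyl)ethan-1-one | CC(=O)c1cc(Cl)ccc1C | intermediate
21 | 1-[2-(bromomethyl)-5-chlorophenyl]ethan-1-one | CC(=O)c1cc(Cl)ccc1CBr | intermediate
22 | rac-1-[2-(bromomethyl)-5-chlorophenyl]ethan-1-ol | CC(O)c1cc(Cl)ccc1CBr | intermediate
23 | rac-6-chloro-1-methyl-1,3-dihydro-2-benzofuran | CC1OCc2ccc(Cl)cc21 | intermediate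
24 | 3-bromopropyl acetate | CC(=O)OCCCBr | starting material
25 | rac-{[2-(1-bromoethyl)-4-chlorophenyl]methoxy}trimethylsilane | CC(Br)c1cc(Cl)ccc1CO[Si](C)(C)C | intermediate
26 | (3-acetoxypropyl)zinc bromide | CC(=O)OCCC[Zn]Br | intermediate
27 | (4R)-4-[5-chloro-2-(hydroxymethyl)phenyl]pentyl acetate | C[C@H](CCCOC(C)=O)c1cc(Cl)ccc1CO | intermediate
28 | (4R)-4-[2-(tert-butyldimethylsilyloxymethyl)-5-chlorophenyl]pentyl acetate | C[C@H](CCCOC(C)=O)c1cc(Cl)ccc1CO[Si](C)(C)C(C)(C)C | intermediate
29 | methyl 2-bromoprop-2-enoate | C=C(Br)C(=O)OC | starting material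
30 | pinacol boronate of 28 (Bpin in place of Cl) | C[C@H](CCCOC(C)=O)c1cc(B2OC(C)(C)C(C)(C)O2)ccc1CO[Si](C)(C)C(C)(C)C | intermediate
31 | methyl 2-{3-[(2R)-5-acetoxypentan-2-yl]-4-(tert-butyldimethylsilyloxymethyl)phenyl}prop-2-enoate | C=C(C(=O)OC)c1ccc(CO[Si](C)(C)C(C)(C)C)c([C@H](C)CCCOC(C)=O)c1 | intermediate
32 | Michael adduct: 18 carrying CH2–CH(Ar)–CO2Me at C3 (C3 and C2' epimers, free C4–OH) | C=C1C(=O)O[C@H]2C[C@H](C)C3=C(C[C@H]12)[C@@](C)(O)C(CC(C(=O)OC)c1ccc(CO[Si](C)(C)C(C)(C)C)c([C@H](C)CCCOC(C)=O)c1)C3=O | intermediate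
33 | keto lactone: target skeleton with C2=O, cis-fused δ-lactone, aryl configured as in the target, benzylic OTBS | C=C1C(=O)O[C@H]2C[C@H](C)C3=C(C[C@H]12)[C@@]1(C)OC(=O)[C@@H](c2ccc(CO[Si](C)(C)C(C)(C)C)c([C@H](C)CCCOC(C)=O)c2)C[C@H]1C3=O | intermediate
34 | C2 alcohol: as 33 with C2–OH cis to the δ-lactone (configuration of the target) | C=C1C(=O)O[C@H]2C[C@H](C)C3=C(C[C@H]12)[C@@]1(C)OC(=O)[C@@H](c2ccc(CO[Si](C)(C)C(C)(C)C)c([C@H](C)CCCOC(C)=O)c2)C[C@H]1[C@H]3O | intermediate
35 | O-TBS ether of the target | C=C1C(=O)O[C@H]2C[C@H](C)C3=C(C[C@H]12)[C@@]1(C)OC(=O)[C@@H](c2ccc(CO[Si](C)(C)C(C)(C)C)c([C@H](C)CCCOC(C)=O)c2)C[C@H]1[C@H]3OC(C)=O | intermediate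
36 | CNP0205574.1: (2R,3S,4S,7R,8S,10S) guaianolide core, (2'R) α-aryl δ-lactone, (R) side chain | C=C1C(=O)O[C@H]2C[C@H](C)C3=C(C[C@H]12)[C@@]1(C)OC(=O)[C@@H](c2ccc(CO)c([C@H](C)CCCOC(C)=O)c2)C[C@H]1[C@H]3OC(C)=O | target

## Step count and risks

Total steps: 21 (14 in the main line, 1 for the diene, 6 for the arene). Longest linear sequence: 14 steps (1–3, 5–11, 18–21).

The three steps most likely to fail:

Step 2 (the proposed new aldolisation; enantioselectivity and turnover are unproven). The fallback sets out from 2: stirring with aqueous Na2CO3, the known cyclisation, gives racemic 4-hydroxy-4-methylcyclopent-2-en-1-one F1, which is resolved by preparative chiral-phase SFC. The (S)-enantiomer is 3, where the route resumes.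

Step 8 (ring expansion, Brook shift and aldol in one flask; the diazoalkane could also give the epoxide, or the silyl ketone might not rearrange). The fallback sets out from 10: BF3·OEt2-promoted homologation with ethyl diazoacetate, in which the chlorinated carbon again does not migrate, gives ethyl (4S,9S,10R)-9-chloro-4-hydroxy-2,8-dioxo-12,13-dinorguai-1(5)-en-11-oate F2. Zn/AcOH removes the chlorine to give ethyl (4S,10S)-4-hydroxy-2,8-dioxo-12,13-dinorguai-1(5)-en-11-oate F3. LiOH and then careful acidification give (4S,10S)-4-hydroxy-2,8-dioxo-12,13-dinorguai-1(5)-en-11-oic acid F4. Its amine-catalysed decarboxylative aldol with 11 forms the C7–C11 bond only at C7 and comes back to the route at 15; the C7 epimers are then separated, because the chlorine relay is lost.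

Step 18 (strong base in the presence of the α-methylene lactone; C2' configuration). The fallback sets out from 18 and 31: TMSOTf/Et3N converts 18 into (4S,7R,8S,10S)-2,4-bis(trimethylsilyloxy)guaia-1(5),2,11(13)-trien-12,8-olide F5. Tf2NH-catalysed Mukaiyama–Michael addition of F5 to 31 and aqueous work-up give hydroxy ester 32, which is lactonised separately with CSA in warm toluene, coming back to the route at 33. No strong base then meets the α-methylene lactone.

## Further compounds

F1 | step 2 | rac-4-hydroxy-4-methylcyclopent-2-en-1-one | O=C1C=CC(C)(O)C1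
F2 | step 8 | ethyl (4S,9S,10R)-9-chloro-4-hydroxy-2,8-dioxo-12,13-dinorguai-1(5)-en-11-oate | C[C@H]1[C@H](Cl)C(=O)C(C(=O)OCC)CC2=C1C(=O)C[C@]2(C)O
F3 | step 8 | ethyl (4S,10S)-4-hydroxy-2,8-dioxo-12,13-dinorguai-1(5)-en-11-oate | C[C@H]1CC(=O)C(C(=O)OCC)CC2=C1C(=O)C[C@]2(C)O
F4 | step 8 | (4S,10S)-4-hydroxy-2,8-dioxo-12,13-dinorguai-1(5)-en-11-oic acid | C[C@H]1CC(=O)C(C(=O)O)CC2=C1C(=O)C[C@]2(C)O
F5 | step 18 | (4S,7R,8S,10S)-2,4-bis(trimethylsilyloxy)guaia-1(5),2,11(13)-trien-12,8-olide | C=C1C(=O)O[C@H]2C[C@H](C)C3=C(C[C@H]12)[C@@](C)(O[Si](C)(C)C)C=C3O[Si](C)(C)C
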